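**Plan**

- Retrosynthesis: the two aryl O–CH3 bonds are cut first, then C4a–C5 of the benzene ring (C4a, C5, C6, C7, C8, C8a). That ring carries oxygen on C5 and C7 in the alternating, acetate-type pattern, with the pyranone oxygen on C8a. C8–C7–C6–C5 with their oxygens are therefore a β-keto ester chain on C6 of a monocyclic 4-pyranone, whose C5 is the latent C4a nucleophile.
- Further cuts: C7–C6 of that arm (malonate homologation), C8–C7 (carboxylation of a pyranone methyl), and side-chain C6–C7 (heptanoate numbering; lateral alkylation of 2,6-dimethyl-4-pyranone with a six-carbon iodo ester).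
- Forward: the iodo ester is made from 4-chlorobutanoyl chloride and Meldrum's acid and joined to the ready-made pyranone ring. The acetoacetate arm is then grown on the second methyl, the benzene ring is closed last by intramolecular Claisen condensation, and O-methylation finishes the route.
- Stereochemistry: the only stereocentre (C3, S) comes from a Noyori hydrogenation of the β-keto ester with (S)-BINAP–Ru and is never made acidic at carbon afterwards.

Key step: step 9

Remark on the chemistry: the lithiated pyranones are delocalised dienolates and are written as C-lithio compounds only for bookkeeping.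

**Route**

Step 1
Reactants: 1 4-chlorobutanoyl chloride; 2 Meldrum's acid (2,2-dimethyl-1,3-dioxane-4,6-dione)
Product: 4 methyl 6-chloro-3-oxohexanoate, via acyl Meldrum's acid 3 (not isolated)
Conditions: pyridine, CH2Cl2, 0 °C → rt; dil. HCl wash; then MeOH, reflux
Reagents that add atoms: methanol, CO
Why: C-acylation of Meldrum's acid by the acid chloride followed by methanolysis with loss of acetone and CO2 is the standard Meldrum's acid route to β-keto esters, and the primary chloride is inert under these weakly basic, then neutral conditions.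

Step 2
Reactants: 4 methyl 6-chloro-3-oxohexanoate
Product: 5 methyl (S)-6-chloro-3-hydroxyhexanoate
Conditions: H2 (50 atm), RuCl2[(S)-BINAP] (cat.), MeOH, 50 °C
Reagents that add atoms: none
Why: In this Noyori asymmetric hydrogenation the β-keto ester chelates ruthenium through both carbonyls and the (S)-BINAP ligand directs hydride to one ketone face, which should set C3 as S in the same sense in which this catalyst gives methyl (S)-3-hydroxybutanoate, the remote chlorine not changing the CIP order.

Step 3
Reactants: 5 methyl (S)-6-chloro-3-hydroxyhexanoate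
Product: 6 methyl (S)-3-[(tert-butyldimethylsilyl)oxy]-6-chlorohexanoate
Conditions: TBSCl, imidazole, DMF, rt
Reagents that add atoms: tert-butyldimethylsilyl chloride, CC(C)(C)[Si](C)(C)Cl
Why: Imidazole-promoted silylation caps the secondary alcohol so that it can neither close onto the halide to a tetrahydrofuran nor quench the carbanions used later.

Step 4
Reactants: 6 methyl (S)-3-[(tert-butyldimethylsilyl)oxy]-6-chlorohexanoate
Product: 7 methyl (S)-3-[(tert-butyldimethylsilyl)oxy]-6-iodohexanoate
Conditions: NaI, acetone, reflux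
Reagents that add atoms: sodium iodide, [Na+].[I-]
Why: The Finkelstein exchange, driven by precipitation of NaCl from acetone, turns the sluggish chloride into an iodide that can react with a stabilised carbanion at low temperature.

Step 5
Reactants: 8 2,6-dimethyl-4H-pyran-4-one; 7 methyl (S)-3-[(tert-butyldimethylsilyl)oxy]-6-iodohexanoate
Product: 10 methyl (S)-3-[(tert-butyldimethylsilyl)oxy]-7-(6-methyl-4-oxo-4H-pyran-2-yl)heptanoate, via 2-(lithiomethyl)-6-methyl-4H-pyran-4-one 9 (not isolated)
Conditions: 8 (2.5 equiv), LiHMDS (2.4 equiv), THF, −78 °C; then 7 (1 equiv), DMPU, −78 → −30 °C; aq. NH4Cl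
Reagents that add atoms: lithium hexamethyldisilazide, [Li]N([Si](C)(C)C)[Si](C)(C)C (supplies only the lithium of 9)
Why: Lateral deprotonation of a 2-methyl group of the 4-pyranone gives the extended enolate, which should undergo SN2 C-alkylation with the primary iodide at low temperature (lateral alkylation of 2-methyl-4-pyranones), an excess of the cheap anion suppressing double alkylation and the β-branched methyl ester being far less electrophilic than the iodide.

Step 6
Reactants: 10 methyl (S)-3-[(tert-butyldimethylsilyl)oxy]-7-(6-methyl-4-oxo-4H-pyran-2-yl)heptanoate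
Product: 12 2-{6-[(5S)-5-[(tert-butyldimethylsilyl)oxy]-7-methoxy-7-oxoheptyl]-4-oxo-4H-pyran-2-yl}acetic acid, via 6-(lithiomethyl)pyranone 11 (not isolated)
Conditions: LiHMDS (1.05 equiv), THF, −78 °C; CO2 (g), −78 → −20 °C; cold 1 M HCl to pH 3; crude acid used at once
Reagents that add atoms: lithium hexamethyldisilazide, [Li]N([Si](C)(C)C)[Si](C)(C)C (supplies only the lithium of 11); carbon dioxide, O=C=O
Why: The second lateral lithiation should take place at the remaining methyl, which is less hindered and gives a more stable primary carbanion than the substituted methylene and is far more acidic than the ester α-CH2, and the extended enolate is trapped on carbon by CO2 (carboxylation of a lithiated 2-methyl-4-pyranone) at a temperature where the β-silyloxy ester is stable.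

Step 7
Reactants: 12 2-{6-[(5S)-5-[(tert-butyldimethylsilyl)oxy]-7-methoxy-7-oxoheptyl]-4-oxo-4H-pyran-2-yl}acetic acid; 13 potassium monomethyl malonate
Product: 16 methyl (S)-3-[(tert-butyldimethylsilyl)oxy]-7-[6-(4-methoxy-2,4-dioxobutyl)-4-oxo-4H-pyran-2-yl]heptanoate, via acyl imidazolide 14 (not isolated), via acylmalonic half-ester 15 (not isolated)
Conditions: CDI, THF, rt; then 13, MgCl2, Et3N, MeCN/THF, rt → 40 °C; 1 M HCl, 0 °C
Reagents that add atoms: 1,1'-carbonyldiimidazole, O=C(n1ccnc1)n1ccnc1 (supplies only the imidazolyl group of 14)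
Why: In this Masamune–Brooks homologation the acyl imidazolide acylates the magnesium enolate of the malonate half-ester on carbon and the adduct loses CO2 on acidification, giving the β-keto ester under near-neutral conditions that spare the silyl ether and both methyl esters.

Step 8
Reactants: 16 methyl (S)-3-[(tert-butyldimethylsilyl)oxy]-7-[6-(4-methoxy-2,4-dioxobutyl)-4-oxo-4H-pyran-2-yl]heptanoate
Product: 17 methyl (S)-3-hydroxy-7-[6-(4-methoxy-2,4-dioxobutyl)-4-oxo-4H-pyran-2-yl]heptanoate
Conditions: HF·pyridine, THF/pyridine, 0 °C → rt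
Reagents that add atoms: none
Why: Formation of the strong Si–F bond drives cleavage of the TBS ether with buffered HF·pyridine, a weakly acidic desilylation that leaves the enolisable β-keto ester, the pyranone and the methyl esters untouched.

Step 9
Reactants: 17 methyl (S)-3-hydroxy-7-[6-(4-methoxy-2,4-dioxobutyl)-4-oxo-4H-pyran-2-yl]heptanoate
Product: 19 methyl (S)-7-(5,7-dihydroxy-4-oxo-4H-chromen-2-yl)-3-hydroxyheptanoate, via chromene-4,5,7-trione tautomer 18 (not isolated)
Conditions: NaOMe (5 equiv), dry degassed MeOH, Ar, 0 °C → rt; then 1 M HCl to pH 2–3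
Reagents that add atoms: none
Why: Methoxide deprotonates the doubly activated arm, and the tautomer deprotonated at the CH2 next to the ring is a dienolate running through pyranone C6=C5 to O4; its α-carbon C5 (the future C4a) adds to the terminal ester carbonyl, methoxide is expelled to give trione 18, and two enolisations aromatise it to the 5,7-diol 19. The closest known reaction type is the base-induced biomimetic Claisen cyclisation of 3,5,7-triketo esters and of their pyrone-masked forms to acylphloroglucinols and 5,7-dihydroxychromones. The benzene ring closes in a 6-(enolexo)-exo-trig mode. No stereocentre is formed, and C3 of the side chain carries no acidic hydrogen and keeps its S configuration. The step needs C-acylation at C5 rather than aldol-type folding, O-acylation or intermolecular condensation; the intact pyranone holds three chain carbonyls in a ring so that C5 onto the ester is the only six-membered closure within reach and the only one that ends in an aromatic ring, the enolised pyranone is a poor acceptor for methoxide, and the remote hydroxy ester has no nucleophile within reach and exchanges only degenerately with NaOMe/MeOH. Acidification returns the neutral diol and recloses to the chromone any pyranone that methoxide has opened.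

Step 10
Reactants: 19 methyl (S)-7-(5,7-dihydroxy-4-oxo-4H-chromen-2-yl)-3-hydroxyheptanoate
Product: 20 methyl (S)-7-(5,7-dimethoxy-4-oxo-4H-chromen-2-yl)-3-hydroxyheptanoate (penithochromone Q)
Conditions: Me2SO4 (excess), K2CO3, acetone, reflux
Reagents that add atoms: dimethyl sulfate, COS(=O)(=O)OC
Why: In this Williamson-type O-methylation K2CO3 ionises only the two phenols (the chelated 5-OH needs excess reagent and heating) while the aliphatic alcohol stays protonated and unreactive, and the hard methylating agent favours O- over C-methylation.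

**Compound list**

1 | 4-chlorobutanoyl chloride | O=C(Cl)CCCCl | starting material
2 | Meldrum's acid (2,2-dimethyl-1,3-dioxane-4,6-dione) | CC1(C)OC(=O)CC(=O)O1 | starting material
3 | 5-(4-chloro-1-hydroxybutylidene)-2,2-dimethyl-1,3-dioxane-4,6-dione (acyl Meldrum's acid) | CC1(C)OC(=O)C(=C(O)CCCCl)C(=O)O1 | intermediate
4 | methyl 6-chloro-3-oxohexanoate | COC(=O)CC(=O)CCCCl | intermediate
5 | methyl (S)-6-chloro-3-hydroxyhexanoate | COC(=O)C[C@@H](O)CCCCl | intermediate
6 | methyl (S)-3-[(tert-butyldimethylsilyl)oxy]-6-chlorohexanoate | COC(=O)C[C@@H](O[Si](C)(C)C(C)(C)C)CCCCl | intermediate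
7 | methyl (S)-3-[(tert-butyldimethylsilyl)oxy]-6-iodohexanoate | COC(=O)C[C@@H](O[Si](C)(C)C(C)(C)C)CCCI | intermediate
8 | 2,6-dimethyl-4H-pyran-4-one | Cc1cc(=O)cc(C)o1 | starting material
9 | 2-(lithiomethyl)-6-methyl-4H-pyran-4-one | [Li]Cc1cc(=O)cc(C)o1 | intermediate
10 | methyl (S)-3-[(tert-butyldimethylsilyl)oxy]-7-(6-methyl-4-oxo-4H-pyran-2-yl)heptanoate | COC(=O)C[C@@H](O[Si](C)(C)C(C)(C)C)CCCCc1cc(=O)cc(C)o1 | intermediate
11 | methyl (S)-3-[(tert-butyldimethylsilyl)oxy]-7-[6-(lithiomethyl)-4-oxo-4H-pyran-2-yl]heptanoate | COC(=O)C[C@@H](O[Si](C)(C)C(C)(C)C)CCCCc1cc(=O)cc(C[Li])o1 | intermediate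
12 | 2-{6-[(5S)-5-[(tert-butyldimethylsilyl)oxy]-7-methoxy-7-oxoheptyl]-4-oxo-4H-pyran-2-yl}acetic acid | COC(=O)C[C@@H](O[Si](C)(C)C(C)(C)C)CCCCc1cc(=O)cc(CC(=O)O)o1 | intermediate
13 | potassium monomethyl malonate | COC(=O)CC(=O)[O-].[K+] | starting material
14 | methyl (S)-3-[(tert-butyldimethylsilyl)oxy]-7-{6-[2-(1H-imidazol-1-yl)-2-oxoethyl]-4-oxo-4H-pyran-2-yl}heptanoate (acyl imidazolide) | COC(=O)C[C@@H](O[Si](C)(C)C(C)(C)C)CCCCc1cc(=O)cc(CC(=O)n2ccnc2)o1 | intermediate
15 | 4-{6-[(5S)-5-[(tert-butyldimethylsilyl)oxy]-7-methoxy-7-oxoheptyl]-4-oxo-4H-pyran-2-yl}-2-(methoxycarbonyl)-3-oxobutanoic acid (acylmalonic half-ester) | COC(=O)C[C@@H](O[Si](C)(C)C(C)(C)C)CCCCc1cc(=O)cc(CC(=O)C(C(=O)O)C(=O)OC)o1 | intermediate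
16 | methyl (S)-3-[(tert-butyldimethylsilyl)oxy]-7-[6-(4-methoxy-2,4-dioxobutyl)-4-oxo-4H-pyran-2-yl]heptanoate | COC(=O)C[C@@H](O[Si](C)(C)C(C)(C)C)CCCCc1cc(=O)cc(CC(=O)CC(=O)OC)o1 | intermediate
17 | methyl (S)-3-hydroxy-7-[6-(4-methoxy-2,4-dioxobutyl)-4-oxo-4H-pyran-2-yl]heptanoate | COC(=O)C[C@@H](O)CCCCc1cc(=O)cc(CC(=O)CC(=O)OC)o1 | intermediate
18 | methyl (S)-3-hydroxy-7-(4,5,7-trioxo-5,6,7,8-tetrahydro-4H-chromen-2-yl)heptanoate | COC(=O)C[C@@H](O)CCCCC1=CC(=O)C2=C(O1)CC(=O)CC2=O | intermediate
19 | methyl (S)-7-(5,7-dihydroxy-4-oxo-4H-chromen-2-yl)-3-hydroxyheptanoate | COC(=O)C[C@@H](O)CCCCc1cc(=O)c2c(O)cc(O)cc2o1 | intermediate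
20 | methyl (S)-7-(5,7-dimethoxy-4-oxo-4H-chromen-2-yl)-3-hydroxyheptanoate (penithochromone Q) | COC(=O)C[C@@H](O)CCCCc1cc(=O)c2c(OC)cc(OC)cc2o1 | target

**Step count and risks**

Total: 10 steps. Longest linear sequence: 10 steps (1 → 20); pyranone 8 enters at step 5 and malonate 13 at step 7.

Steps most likely to fail:

Step 5. The extended enolate may attack the methyl ester of the iodide (Claisen-type acylation) or remove its α-proton with loss of silanolate, and proton exchange with the first product may lead to a second alkylation. Fallback: aldol addition, dehydration and hydrogenation in place of the SN2 alkylation, setting out from 7 and 9 and coming back at 10. Kornblum oxidation of 7 (NaHCO3, DMSO, 120 °C, short heating) would give methyl (S)-3-[(tert-butyldimethylsilyl)oxy]-6-oxohexanoate F1. At −78 °C anion 9 adds to an aldehyde far faster than to an ester, which should give the carbinol methyl (3S)-3-[(tert-butyldimethylsilyl)oxy]-6-hydroxy-7-(6-methyl-4-oxo-4H-pyran-2-yl)heptanoate F2 as both C6 epimers. Mesylation (MsCl, Et3N, CH2Cl2, 0 °C) would give methyl (3S)-3-[(tert-butyldimethylsilyl)oxy]-6-[(methylsulfonyl)oxy]-7-(6-methyl-4-oxo-4H-pyran-2-yl)heptanoate F3. DBU-induced elimination through the acidic C7–H would then give methyl (S,E)-3-[(tert-butyldimethylsilyl)oxy]-7-(6-methyl-4-oxo-4H-pyran-2-yl)hept-6-enoate F4. Hydrogenation of this exocyclic alkene (H2, Pd/C, EtOAc), the reduction that takes 2-styryl-γ-pyrones to their 2-phenethyl congeners, returns 10.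

Step 6. Deprotonation may occur at the already substituted methylene or at the ester α-carbon (followed by β-elimination of silanolate), and the pyranylacetic acid may lose CO2 during isolation or activation. Fallback: a route to the arm without amide base and without the free acid, setting out from 10 and coming back at 16. Condensation of the activated methyl with DMF dimethyl acetal (N-methylimidazole cat., 120 °C) is sterically selective for CH3 over the substituted methylene and does not touch a simple ester. It would give the enaminone methyl (S,E)-3-[(tert-butyldimethylsilyl)oxy]-7-{6-[2-(dimethylamino)ethenyl]-4-oxo-4H-pyran-2-yl}heptanoate F5. Mild aqueous acid (AcOH, H2O, THF) would hydrolyse it to the aldehyde methyl (S)-3-[(tert-butyldimethylsilyl)oxy]-7-[4-oxo-6-(2-oxoethyl)-4H-pyran-2-yl]heptanoate F6. Roskamp homologation of F6 (methyl diazoacetate, SnCl2 cat., CH2Cl2) would give β-keto ester 16 directly, so that steps 6 and 7 are both replaced.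

Step 9. Methoxide may open the pyranone by conjugate addition so that aldol-type foldings of the freed chain compete. The strongly delocalised enolate may also be too unreactive to close before the β-hydroxy ester suffers dehydration or retro-aldol cleavage. Fallback: the benzene ring is taken from an aromatic building block instead of being made, setting out from 7 and coming back at 20. Claisen condensation of commercial 2'-hydroxy-4',6'-dimethoxyacetophenone with ethyl acetate (NaH, THF, reflux) would give 1-(2-hydroxy-4,6-dimethoxyphenyl)butane-1,3-dione F7. Cyclodehydration (HCl, AcOH) would give 5,7-dimethoxy-2-methyl-4H-chromen-4-one F8. Lateral lithiation (LiHMDS, THF, −78 °C) to 2-(lithiomethyl)-5,7-dimethoxy-4H-chromen-4-one F9 and alkylation with 7 would give methyl (S)-3-[(tert-butyldimethylsilyl)oxy]-7-(5,7-dimethoxy-4-oxo-4H-chromen-2-yl)heptanoate F10. Desilylation with HF·pyridine as in step 8 then gives 20.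

**Further compounds**

F1 | step 5 | methyl (S)-3-[(tert-butyldimethylsilyl)oxy]-6-oxohexanoate | COC(=O)C[C@@H](O[Si](C)(C)C(C)(C)C)CCC=O
F2 | step 5 | methyl (3S)-3-[(tert-butyldimethylsilyl)oxy]-6-hydroxy-7-(6-methyl-4-oxo-4H-pyran-2-yl)heptanoate | COC(=O)C[C@@H](O[Si](C)(C)C(C)(C)C)CCC(O)Cc1cc(=O)cc(C)o1
F3 | step 5 | methyl (3S)-3-[(tert-butyldimethylsilyl)oxy]-6-[(methylsulfonyl)oxy]-7-(6-methyl-4-oxo-4H-pyran-2-yl)heptanoate | COC(=O)C[C@@H](O[Si](C)(C)C(C)(C)C)CCC(OS(C)(=O)=O)Cc1cc(=O)cc(C)o1
F4 | step 5 | methyl (S,E)-3-[(tert-butyldimethylsilyl)oxy]-7-(6-methyl-4-oxo-4H-pyran-2-yl)hept-6-enoate | COC(=O)C[C@@H](O[Si](C)(C)C(C)(C)C)CC/C=C/c1cc(=O)cc(C)o1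
F5 | step 6 | methyl (S,E)-3-[(tert-butyldimethylsilyl)oxy]-7-{6-[2-(dimethylamino)ethenyl]-4-oxo-4H-pyran-2-yl}heptanoate | COC(=O)C[C@@H](O[Si](C)(C)C(C)(C)C)CCCCc1cc(=O)cc(/C=C/N(C)C)o1
F6 | step 6 | methyl (S)-3-[(tert-butyldimethylsilyl)oxy]-7-[4-oxo-6-(2-oxoethyl)-4H-pyran-2-yl]heptanoate | COC(=O)C[C@@H](O[Si](C)(C)C(C)(C)C)CCCCc1cc(=O)cc(CC=O)o1
F7 | step 9 | 1-(2-hydroxy-4,6-dimethoxyphenyl)butane-1,3-dione | CC(=O)CC(=O)c1c(O)cc(OC)cc1OC
F8 | step 9 | 5,7-dimethoxy-2-methyl-4H-chromen-4-one | Cc1cc(=O)c2c(OC)cc(OC)cc2o1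
F9 | step 9 | 2-(lithiomethyl)-5,7-dimethoxy-4H-chromen-4-one | [Li]Cc1cc(=O)c2c(OC)cc(OC)cc2o1
F10 | step 9 | methyl (S)-3-[(tert-butyldimethylsilyl)oxy]-7-(5,7-dimethoxy-4-oxo-4H-chromen-2-yl)heptanoate | COC(=O)C[C@@H](O[Si](C)(C)C(C)(C)C)CCCCc1cc(=O)c2c(OC)cc(OC)cc2o1
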